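**Plan**

1. Retrosynthesis: the ring A phenol is traced back to its methyl ether. Ring B is then opened at C3'–C4' and C5'–C6' after adding back H2 and PhSOH, giving a 2-aryloxy-3-bromobuta-1,3-diene and a 1-bromovinyl sulfoxide.
2. The diene is cut at its enol-ether C=CH2 bond (ester methylenation) and at the acyl–O bond, leading to 4,5,6-tribromoguaiacol and on to guaiacol.
3. Forward: ring A is bought as guaiacol and brominated; the four-carbon chain is attached as a 2-bromoacrylate and methylenated; ring B is then formed by [4+2] cycloaddition, loss of PhSOH and dehydrogenation; BBr3 frees the phenol.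
4. Enabling feature: ring B carries the ether oxygen at C1' with bromine ortho (C2') and para (C4'). Oxygen and the C2' bromine travel on adjacent diene carbons, and the C4' bromine sits on the dienophile carbon that ends para to oxygen.
5. A sulfinyl group is the removable activator on C4' because it leaves thermally with a neighbouring ring hydrogen and so keeps the C4' bromine; a sulfonyl group there would give up HBr to base instead.
6. Stereochemistry: the target is achiral; the C4' and sulfur stereocentres of the cycloadduct are unselected and are erased by elimination and aromatization.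

Key step: step 5

Assumption: because the target is achiral, commercial racemic phenyl vinyl sulfoxide is used and no stereocontrol is sought anywhere.

**Route**

Step 1
Reactants: 1 guaiacol (2-methoxyphenol)
Product: 2 4,5,6-tribromoguaiacol (2,3,4-tribromo-6-methoxyphenol)
Conditions: Br2 (3.1 equiv), AcOH, rt → 40 °C
Reagents that add atoms: bromine, BrBr
Why: Electrophilic aromatic bromination in which the hydroxyl group directs to C4 and C6 and the methoxy group to C5, while the remaining C3–H (ortho only to OMe, in an already tribrominated ring) is expected to survive three equivalents of bromine.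

Step 2
Reactants: 2 4,5,6-tribromoguaiacol; 3 2,3-dibromopropanoyl chloride (racemic)
Product: 5 2,3,4-tribromo-6-methoxyphenyl 2-bromoprop-2-enoate, via dibromopropanoate ester 4 (not isolated)
Conditions: Et3N (1.05 equiv), CH2Cl2, −20 °C; then Et3N (1.2 equiv), 0 °C → rt, BHT (trace)
Reagents that add atoms: none
Why: O-Acylation of the phenol by the acid chloride is followed in the same flask by base-mediated E1cB dehydrobromination of the α-bromo ester (acidic α-hydrogen, β-bromide leaving), the standard entry to 2-bromoacrylic esters; adding the base in two portions keeps free phenoxide away from the Michael acceptor.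

Step 3
Reactants: 5 2,3,4-tribromo-6-methoxyphenyl 2-bromoprop-2-enoate
Product: 6 1,2,3-tribromo-4-[(3-bromobuta-1,3-dien-2-yl)oxy]-5-methoxybenzene
Conditions: Cp2TiMe2 (2.5 equiv), PhMe/THF, 65 °C, dark, BHT (trace); filtration through basic alumina
Reagents that add atoms: Cp2TiMe2 (dimethyltitanocene, Petasis reagent), [CH3-].[CH3-].[Ti+4].c1cc[cH-]c1.c1cc[cH-]c1
Why: Petasis methylenation, in which Cp2TiMe2 loses methane on heating to give Cp2Ti=CH2 that adds [2+2] to the ester carbonyl and cycloreverts to the enol ether and Cp2Ti=O; the reaction is established for aryl esters and for α,β-unsaturated esters (which give 2-oxy dienes), and its non-acidic conditions suit the enol ether.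

Step 4
Reactants: 7 phenyl vinyl sulfoxide (racemic)
Product: 9 (1-bromoethenyl) phenyl sulfoxide (racemic), via 1,2-dibromoethyl sulfoxide 8 (not isolated)
Conditions: Br2 (1.05 equiv), CH2Cl2, 0 °C; then DBU (1.1 equiv), 0 °C → rt
Reagents that add atoms: bromine, BrBr
Why: Bromine addition to the vinyl group followed by base-induced dehydrobromination that removes the most acidic proton (α to sulfinyl and bromine) and expels the β-bromide, the same addition–elimination sequence by which 1-halovinyl sulfones and sulfoxides are prepared.

Step 5
Reactants: 6 1,2,3-tribromo-4-[(3-bromobuta-1,3-dien-2-yl)oxy]-5-methoxybenzene; 9 (1-bromoethenyl) phenyl sulfoxide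
Product: 13 1,2,3-tribromo-4-(2,4-dibromophenoxy)-5-methoxybenzene, via sulfinylcyclohexene adduct 10 (not isolated), via cyclohexa-1,3-diene 11 (not isolated), via cyclohexa-1,4-diene 12 (not isolated)
Conditions: 9 (2 equiv), BHT (cat.), PhMe, 120 °C, sealed tube; then DDQ (1.5 equiv), rt → 60 °C
Reagents that add atoms: none
Why: A concerted, asynchronous normal-demand Diels–Alder reaction joins the nucleophilic enol-ether terminus C6' of diene 6 to the unsubstituted CH2 (C5') of 9 and C3' to the bromine- and sulfinyl-bearing carbon (C4'), closing ring B as a cyclohexene by intermolecular suprafacial [4+2] cycloaddition to give 10. The closest known reaction type is the use of aryl vinyl sulfoxides as alkyne equivalents towards 2-oxygenated dienes, where cycloaddition is followed in the same pot by thermal syn-elimination (Ei) of the sulfenic acid. Here the tertiary sulfoxide of 10 takes a cis hydrogen from C3' or C5' and leaves as PhSOH, so the bromine stays on C4' as a vinylic bromide in 11 and 12, whereas a sulfonyl group in its place would have to be removed by base, which would expel bromide instead. The new C4' stereocentre arises next to the racemic sulfur centre under no control and needs none, since elimination and aromatization erase both. The selectivity that matters is regiochemical: the aryloxy group is a stronger π-donor than the C2' bromine and puts the largest HOMO coefficient on C6', so the sulfinyl-bearing carbon should end para to oxygen and fix bromine at C4'. DDQ then abstracts hydride and a proton from either diene to give the arene, and because the ether oxygen and both ring B bromines sit on sp2 carbons none of them can be lost on the way.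

Step 6
Reactants: 13 1,2,3-tribromo-4-(2,4-dibromophenoxy)-5-methoxybenzene
Product: 14 3,4,5-tribromo-2-(2,4-dibromophenoxy)phenol (CNP0186272.0)
Conditions: BBr3 (3 equiv), CH2Cl2, −78 → 0 °C; then H2O
Reagents that add atoms: none
Why: Lewis-acid ether cleavage in which BBr3 complexes the methoxy oxygen and bromide attacks the methyl group in an SN2 step, while the diaryl ether (no sp3 C–O bond) and the aryl bromides are inert; hydrolysis of the aryl borate gives the phenol.

**Compound list**

1 | guaiacol (2-methoxyphenol) | COc1ccccc1O | starting material
2 | 4,5,6-tribromoguaiacol (2,3,4-tribromo-6-methoxyphenol) | COc1cc(Br)c(Br)c(Br)c1O | intermediate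
3 | 2,3-dibromopropanoyl chloride (racemic) | O=C(Cl)C(Br)CBr | starting material
4 | 2,3,4-tribromo-6-methoxyphenyl 2,3-dibromopropanoate (racemic, not isolated) | COc1cc(Br)c(Br)c(Br)c1OC(=O)C(Br)CBr | intermediate
5 | 2,3,4-tribromo-6-methoxyphenyl 2-bromoprop-2-enoate | COc1cc(Br)c(Br)c(Br)c1OC(=O)C(Br)=C | intermediate
6 | 1,2,3-tribromo-4-[(3-bromobuta-1,3-dien-2-yl)oxy]-5-methoxybenzene | COc1cc(Br)c(Br)c(Br)c1OC(=C)C(Br)=C | intermediate
7 | phenyl vinyl sulfoxide, (ethenylsulfinyl)benzene (racemic at sulfur) | C=CS(=O)c1ccccc1 | starting material
8 | (1,2-dibromoethyl) phenyl sulfoxide (racemic mixture of diastereomers, not isolated) | BrCC(Br)S(=O)c1ccccc1 | intermediate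
9 | (1-bromoethenyl) phenyl sulfoxide (racemic at sulfur) | C=C(Br)S(=O)c1ccccc1 | intermediate
10 | 1,2,3-tribromo-4-{[2,4-dibromo-4-(phenylsulfinyl)cyclohex-1-en-1-yl]oxy}-5-methoxybenzene (racemic, both diastereomers at C4'/S, not isolated) | COc1cc(Br)c(Br)c(Br)c1OC1=C(Br)CC(Br)(S(=O)c2ccccc2)CC1 | intermediate
11 | 1,2,3-tribromo-4-[(2,4-dibromocyclohexa-1,3-dien-1-yl)oxy]-5-methoxybenzene (not isolated) | COc1cc(Br)c(Br)c(Br)c1OC1=C(Br)C=C(Br)CC1 | intermediate
12 | 1,2,3-tribromo-4-[(2,4-dibromocyclohexa-1,4-dien-1-yl)oxy]-5-methoxybenzene (not isolated) | COc1cc(Br)c(Br)c(Br)c1OC1=C(Br)CC(Br)=CC1 | intermediate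
13 | 1,2,3-tribromo-4-(2,4-dibromophenoxy)-5-methoxybenzene | COc1cc(Br)c(Br)c(Br)c1Oc1ccc(Br)cc1Br | intermediate
14 | 3,4,5-tribromo-2-(2,4-dibromophenoxy)phenol | Oc1cc(Br)c(Br)c(Br)c1Oc1ccc(Br)cc1Br | target

**Step count**

Total: 6 steps. Longest linear sequence: 5 steps (1, 2, 3, 5, 6); step 4 is a one-step side branch.

**Steps most likely to fail, with fallbacks**

Step 5. The cycloaddition may be too slow, because the diene is made less electron-rich by its bromine and by the polybrominated aryloxy group and a sulfinyl group is only a modest activator. Diene dimerisation or polymerisation and re-addition of the liberated sulfenic acid could then compete, and the C2' bromine may erode the regiocontrol. The fallback replaces the cycloaddition by a direct C–O arylation. It sets out from phenol 2, which is heated in aqueous NaOH/dioxane with bis(2,4-dibromophenyl)iodonium chloride F1. F1 is made from 1,3-dibromobenzene, I2 and KIO3 in concentrated H2SO4 and precipitated with NaCl. The phenoxide should take over one 2,4-dibromophenyl group and give methyl ether 13, where the route is rejoined before step 6.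

Step 3. The 2-bromoacrylate may suffer conjugate addition or radical polymerisation, or lose its vinylic bromine to low-valent titanium, while the carbene is generated hot; the product diene may also dimerise at that temperature. The fallback moves the C2' bromine to a late electrophilic substitution, so that no bromoacrylate meets the titanium reagent. It sets out from 2, which is acylated with acryloyl chloride and Et3N to 2,3,4-tribromo-6-methoxyphenyl prop-2-enoate F2. F2 is methylenated with Cp2TiMe2 to 1,2,3-tribromo-4-(buta-1,3-dien-2-yloxy)-5-methoxybenzene F3. Heating F3 with 9 in toluene at 120 °C and then adding DDQ should lead through the sulfinylcyclohexene adduct F4, the cyclohexa-1,3-diene F5 and the cyclohexa-1,4-diene F6 to 1,2,3-tribromo-4-(4-bromophenoxy)-5-methoxybenzene F7. One equivalent of Br2 in AcOH is then expected to brominate ring B ortho to the ether oxygen, which returns to the route at 13.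

Step 4. The HBr formed may reversibly deoxygenate the sulfoxide, or the dehydrobromination may run in the wrong sense and give 2-bromovinyl isomers. The fallback replaces addition–elimination by deprotonation and electrophilic bromination. It sets out from 7, which is deprotonated at the α-vinylic position with LDA (LiN(iPr)2) in THF at −78 °C to (1-lithioethenyl) phenyl sulfoxide F8. Quenching with 1,2-dibromotetrachloroethane should give 9, where the route is rejoined.

Further compounds
F1 | step 5 | bis(2,4-dibromophenyl)iodonium chloride | Brc1ccc([I+]c2ccc(Br)cc2Br)c(Br)c1.[Cl-]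
F2 | step 3 | 2,3,4-tribromo-6-methoxyphenyl prop-2-enoate | COc1cc(Br)c(Br)c(Br)c1OC(=O)C=C
F3 | step 3 | 1,2,3-tribromo-4-(buta-1,3-dien-2-yloxy)-5-methoxybenzene | COc1cc(Br)c(Br)c(Br)c1OC(=C)C=C
F4 | step 3 | 1,2,3-tribromo-4-{[4-bromo-4-(phenylsulfinyl)cyclohex-1-en-1-yl]oxy}-5-methoxybenzene (racemic, both diastereomers) | COc1cc(Br)c(Br)c(Br)c1OC1=CCC(Br)(S(=O)c2ccccc2)CC1
F5 | step 3 | 1,2,3-tribromo-4-[(4-bromocyclohexa-1,3-dien-1-yl)oxy]-5-methoxybenzene | COc1cc(Br)c(Br)c(Br)c1OC1=CC=C(Br)CC1
F6 | step 3 | 1,2,3-tribromo-4-[(4-bromocyclohexa-1,4-dien-1-yl)oxy]-5-methoxybenzene | COc1cc(Br)c(Br)c(Br)c1OC1=CCC(Br)=CC1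
F7 | step 3 | 1,2,3-tribromo-4-(4-bromophenoxy)-5-methoxybenzene | COc1cc(Br)c(Br)c(Br)c1Oc1ccc(Br)cc1
F8 | step 4 | (1-lithioethenyl) phenyl sulfoxide | [Li]C(=C)S(=O)c1ccccc1
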